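**First instants.** Starting material loses 36.0% in the first 2.00 min of the red run, and 16.7% in the first 15.0 min of the ochre run.

| setting | ochre | red | north-west | south-west | north-east |
|---|---|---|---|---|---|
| starting material | 0.34 M | 0.75 M | 0.50 M | 0.50 M | 0.50 M |
| coupling partner | 1.5 equiv | 1.5 equiv | 1.50 equiv | 1.50 equiv | 1.50 equiv |
| second substrate | 1 equiv | 1 equiv | 1.00 equiv | 1.00 equiv | 1.00 equiv |
| temperature | 5 °C | 38 °C | 50 °C | 20 °C | −10 °C |
| remark | run made earlier | run made earlier |  |  |  |
| time |  |  | 20 min | 20 min | 20 min |

| run | time / min | target / % | starting material / % |
|---|---|---|---|
| ochre | 15.0 | 15.4 | 83.3 |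
| ochre | 25.0 | 24.0 | 75.7 |
| ochre | 40.0 | 32.9 | 66.0 |
| ochre | 60.0 | 42.9 | 56.3 |
| ochre | 80.0 | 47.3 | 52.0 |
| ochre | 120 | 54.3 | 43.0 |
| ochre | 180 | 61.2 | 40.4 |
| red | 2.00 | 38.8 | 64.0 |
| red | 5.00 | 55.9 | 46.1 |
| red | 10.0 | 60.8 | 37.3 |
| red | 15.0 | 64.3 | 38.3 |
| red | 20.0 | 60.1 | 38.5 |
| red | 25.0 | 58.2 | 41.2 |
| red | 40.0 | 57.3 | 45.8 |

(standard deviation of a reading: 1 percentage point)



* the best flask by amount of target, in percent of the starting material charged; "all alike" if 1.5 percentage points covers them all (north-west / south-west / north-east / all alike)
* amount of target at the end, in percent of the starting material charged, north-west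
* amount of target at the end, in percent of the starting material charged, south-west
* amount of target at the end, in percent of the starting material charged, north-east

I follow one molecule of starting material. At the opening there is no target to return, and the coupling partner stands at its charge, so the molecule has a steady chance per minute (pseudo-first-order). But up to the first reading the partner falls along with the starting material, so I use the integrated second-order rate law, which follows both. It gives the time in which the opening rate, at charged partner, would couple half of the starting material: 53.6 min in the ochre run and 2.69 min in the red run. The red reading is no true opening, since target may already be returning by then, so I treat the red figure as an upper estimate. I scale both to equal partner concentration. They then differ by a factor of 9.03, which over that temperature gap means an activation energy of 48.0 kJ mol⁻¹. With partner at 0.750 M, this meeting half-life comes to 2.03 min in north-west, 12.6 min in south-west and 119 min in north-east.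

**The middle.** What counts is how many meeting half-lives the time grants. In north-east the time is shorter than one half-life, so that flask stays in its opening, and I reckon 11.0% of target. South-west is granted 1.59. The ochre run stood at 1.49 after 80.0 min with 47.3%, and the red run at 1.86 after 5.00 min with 55.9%. South-west lies between them in concentration, so I take the midpoint, 51.6%.

**The end.** The red run read its peak, 64.3%, at 5.58 half-lives. It then sank to 57.3% at 40.0 min while starting material climbed back, which reads as free partner disappearing. North-west is granted 9.87, more than the red peak's count. It is also more dilute than red and hotter. So I put north-west past its peak and under south-west, without a figure I could defend.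

**The result.** The forecast names south-west, with 42% in north-west, 47% in south-west and 10% in north-east, holding that “partner loss pulls target down”. The flasks give south-west as best, with 37.8% in north-west, 51.0% in south-west and 9.05% in north-east.

    starting material + coupling partner ⇌ target (K = 2.20 L mol⁻¹, k = 0.590 L mol⁻¹ min⁻¹, Ea = 53.0 kJ mol⁻¹, ΔH = −19.0 kJ mol⁻¹)
    second substrate + coupling partner ⇌ second product (K = 2.10 L mol⁻¹, k = 0.0130 L mol⁻¹ min⁻¹, Ea = 87.0 kJ mol⁻¹, ΔH = −14.0 kJ mol⁻¹)
    coupling partner → decomposed reagent (k = 0.0350 min⁻¹, Ea = 87.0 kJ mol⁻¹)
    (constants at 50 °C)

**What ran.** In north-west, target stood at 44.7% at 10.0 min and at 37.8% at 20.0 min, while coupling partner went from 46.1% to 34.5% of its charge and decomposed reagent reached 0.259 M. In north-east, the forward half-life of starting material at 9.57 min was 150 min, beside my 119 min, with 94% of the partner left at the end. The neighbour of north-east at 2.0 M cuts my meeting half-life to 29.7 min, and the opening rate then gives 37.3%; that flask holds 80% of its partner and 29.5% of target.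

The numbers in the tables were generated by integration for substances that don't exist; scatter was added.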